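common to all: first end groups 0.10 M

|  | scavenger | solid second end groups | remark | time |
|---|---|---|---|---|
| south-east | 0.080 M | 0.15 M | run made earlier |  |
| east | 0.080 M | 0.24 M | run made earlier |  |
| south | 0.16 M | 0.11 M | run made earlier |  |
| flask | 0.0800 M | 0.110 M |  | 15 h |

- south-east (time / h: first end groups / %, links / %): 1.50: 100.2, 0; 5.00: 95.4, 2.7; 8.00: 94.0, 5.3; 12.0: 86.9, 12.5; 20.0: 80.5, 20.5
- east (time / h: first end groups / %, links / %): 1.50: 100.3, 0; 5.00: 95.2, 4.2; 8.00: 94.8, 7.4; 12.0: 90.0, 8.8; 20.0: 79.5, 21.1
- south (time / h: first end groups / %, links / %): 4.00: 97.4, 3.4; 8.00: 94.1, 6.6; 10.0: 91.4, 7.9; 15.0: 84.7, 15.1; 20.0: 81.7, 20.1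

(readings scatter by 1 percentage point)

- at the start none of the solid second end groups is in solution
- the earlier runs do not show how much of second end groups is bound; that part of a forecast is a guess

- part of the first end groups that has reacted at 15 h
- share of free second end groups in free second end groups and idle adduct together, at 15 h

The east run has 0.24 M of solid second end groups against 0.15 M in the south-east run, and the south run has 0.11 M of them with twice the scavenger, yet after 20.0 h the south-east, east and south runs leave the first end groups at 80.5%, 79.5% and 81.7%, against a scatter of 1 percentage point per reading. So keep a ledger of the first end groups, the limiting reagent in the flask, which is charged with less of them than of solid second end groups. Averaged over the runs at that time, the entry "left" reads 80.6% and the entry "links" 20.6%. Together they make 101%, so at this scatter you need no third entry.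

The entry "left" gives a half-life of 64.2 h, the time in which first end groups halve at the fraction lost per hour so far. The 15 h asked is 0.234 of that, so my ledger for the flask books 15.0% to links and the rest as left. The free share has no entry in these runs.

The forecast gives 15% (12.5% to 17.5%) reacted and a free share of 40% (7% to 85%), saying “The free share is poorly determined”.

The flask gives 14.7% reacted, inside the forecast's range, and a free share of 98.5%, above that range.

    first end groups + second end groups → links + released group (k = 2.70 M⁻¹ h⁻¹)
    second end groups + released group ⇌ idle adduct, settled at all times (K = 7.90 M⁻¹)
    scavenger + released group → scavenged by-product (k = 8.80 M⁻¹ h⁻¹)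
    solid second end groups ⇌ second end groups, rate k4*(cs4 - [second end groups]) while solid is left; crystals form when [second end groups] > cs4 (solubility = 33.0 mM, k = 0.0460 h⁻¹)
    links → over-reaction product (k = 1.60 × 10⁻⁴ h⁻¹)

Counted the same way, the flask's 14.7% gives a half-life of 65.4 h, and the neighbour flask charged with 0.048 M of scavenger, with 85.3% of its first end groups left, gives 65.4 h. In the flask the half-life of released group against scavenger, by that step alone at the concentrations charged, is 0.98 h, far shorter than the 15 h of the run. At 15.0 h c(released group) stands at 0.00197 M, scavenged by-product has reached 0.0127 M, and idle adduct stands at 8.11 × 10⁻⁵ M against 0.00523 M of free second end groups.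

Readings and results are simulated for an exercise; noise was put on by code.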